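**Retrosynthetic overview**
1. The C2-symmetric target is cut through its central 1,4-dioxane (C7–O–C6'–C7'–O–C6). This six-membered ring is traced back to a spiro-1,3-dioxolane in which C7' is a ketal carbon carrying both oxygens of the C6/C7 diol of the other half.
2. Forward, three components are joined in one flask: bis-silyl ether 5 of the 6α,7α-diol, 6α-silyloxy-7-ketone 9 and Et3SiH. Ketalisation gives the five-membered ring, a shift of benzylic C7 from the ketal oxygen to O6' enlarges it to the six-membered ring, and the former carbonyl oxygen is then removed reductively.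
3. Enabling feature: the methoxy group on C12 is para to C8 of aromatic ring C, so the benzylic C7–O bonds of ring B ionise like p-methoxybenzyl ethers. The ketone oxygen on C7' serves as a traceless tether, and the C2 axis lets both halves come from one precursor.
4. Both halves come from (+)-ferruginol, which supplies rings A, B, C and C5/C10. One half goes through the ring-B alkene and α-face dihydroxylation, the other through the 7-ketone and Rubottom oxidation. The C6/C6' oxygens are set there; C7/C7' are set in the key step.
5. Order of ring formation: carbocycles (chiral pool), then spiro-dioxolane, then 1,4-dioxane.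

Key step: step 8

Remark: (+)-ferruginol (natural 5S,10S series) is assumed to be purchasable; abietane numbering is used, and primed numbers mark the half that enters the key step as ketone 9.

**Step 1**
Reactants: 1 (+)-ferruginol
Product: 2 ferruginol methyl ether (12-methoxyabieta-8,11,13-triene)
Conditions: MeI, K2CO3, acetone, reflux
Reagents that add atoms: iodomethane, CI
Why: Williamson-type O-methylation of the phenol is routine and touches no stereocentre.

**Step 2**
Reactants: 2 ferruginol methyl ether
Product: 3 12-methoxyabieta-6,8,11,13-tetraene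
Conditions: DDQ (1.2 equiv), 1,4-dioxane, 100 °C
Reagents that add atoms: none
Why: DDQ benzylic dehydrogenation: hydride abstraction from C7, activated by the para methoxy group on C12, followed by loss of H6 should give the ring-B styrene without touching C5 or C10.

**Step 3**
Reactants: 3 12-methoxyabieta-6,8,11,13-tetraene
Product: 4 12-methoxyabieta-8,11,13-triene-6α,7α-diol
Conditions: OsO4 (2 mol %), NMO, acetone–H2O, rt
Reagents that add atoms: N-methylmorpholine N-oxide, C[N+]1([O-])CCOCC1; water, O
Why: Catalytic OsO4 syn-dihydroxylation should attack the styrene from the α face, opposite the axial C10 methyl and the 4β-methyl, and so set C6 and C7 as the 6α,7α-diol.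

**Step 4**
Reactants: 4 12-methoxyabieta-8,11,13-triene-6α,7α-diol
Product: 5 6α,7α-bis(trimethylsilyloxy)-12-methoxyabieta-8,11,13-triene
Conditions: TMSCl, imidazole, DMF, 0 °C to rt
Reagents that add atoms: chlorotrimethylsilane, C[Si](C)(C)Cl
Why: Standard bis-O-silylation turns the diol into the silyl-ether donor needed for silyl-triflate-catalysed ketalisation; no stereocentre changes.

**Step 5**
Reactants: 2 ferruginol methyl ether
Product: 6 12-methoxyabieta-8,11,13-trien-7-one (sugiol methyl ether)
Conditions: CrO3, AcOH, rt
Reagents that add atoms: chromium trioxide, O=[Cr](=O)=O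
Why: CrO3 benzylic oxidation of the C7 methylene, the ring-B position para-activated by the C12 methoxy group, is the classical entry to the 7-ketone and leaves C5/C10 intact.

**Step 6**
Reactants: 6 12-methoxyabieta-8,11,13-trien-7-one
Product: 7 12-methoxy-7-(triethylsilyloxy)abieta-6,8,11,13-tetraene
Conditions: TESOTf, Et3N, CH2Cl2, 0 °C
Reagents that add atoms: triethylsilyl trifluoromethanesulfonate, CC[Si](CC)(CC)OS(=O)(=O)C(F)(F)F
Why: Soft enolisation and O-silylation should give the only possible enol silane (C6=C7), the substrate for the Rubottom oxidation.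

**Step 7**
Reactants: 7 12-methoxy-7-(triethylsilyloxy)abieta-6,8,11,13-tetraene
Product: 9 12-methoxy-6α-(triethylsilyloxy)abieta-8,11,13-trien-7-one, via silyloxy epoxide 8 (not isolated)
Conditions: mCPBA, hexane–CH2Cl2, −15 to 0 °C
Reagents that add atoms: 3-chloroperoxybenzoic acid, OOC(=O)c1cccc(Cl)c1
Why: Rubottom oxidation: the peracid should epoxidise the enol silane from the α face to silyloxy epoxide 8, which opens with 1,4-silyl shift to the α-silyloxy ketone and sets the C6 oxygen α (equatorial, also the thermodynamically favoured epimer next to the ketone).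

**Step 8**
Reactants: 5 6α,7α-bis(trimethylsilyloxy)-12-methoxyabieta-8,11,13-triene; 9 12-methoxy-6α-(triethylsilyloxy)abieta-8,11,13-trien-7-one
Product: 12 target CNP0327150.1, via spiro-dioxolane 10 (not isolated), via silyl ketal 11 (not isolated)
Conditions: TMSOTf (0.2 equiv), CH2Cl2, 4 Å MS, −78 to −20 °C; then Et3SiH (1.1 equiv), −78 °C
Reagents that add atoms: none
Why: Proposed new method: TMSOTf should first ketalise ketone 9 with the bis-silyl ether 5 (silyl-triflate-catalysed ketalisation with loss of (Me3Si)2O, a known reaction type) to spiro-dioxolane 10, in which the carbonyl oxygen of 9 has become a tether between C7' and C7; on warming, silylation of that tether oxygen should let the C7–O bond ionise to the p-methoxybenzylic cation (C12–OMe para to C8), which is captured by the silyl-ether oxygen on C6' with 1,4-transfer of the Et3Si group, so that the five-membered ring is enlarged to the 1,4-dioxane of silyl ketal 11 by a 1,4 O-to-O shift of C7, and Et3SiH then reduces the cyclic oxocarbenium ion formed from 11. The closest known reaction types are acid-induced migration of p-methoxybenzyl groups between neighbouring oxygens, ring-enlarging transacetalisation of cyclic acetals and Et3SiH/silyl-triflate reduction of cyclic aryl ketals to ethers. Ring closures: the dioxolane forms by addition of the second silyl-ether oxygen to the C7' oxocarbenium ion (5-exo-trig), the dioxane by 6-exo-trig capture of the benzylic cation. Stereocentres: C7 is inverted from 7α-O to 7β-O under thermodynamic control, because the benzylic ether can re-ionise until the trans-diequatorial ring fusion next to the fixed 6α-oxygen is reached, and C7' should take up hydride axially from the α face, anti to the C10' methyl group and trans to H6'. Selectivity needed: head-to-tail connectivity, secured because the ketone half offers only one nucleophilic oxygen (O6', α from step 7) and the diol half only one ionisable non-ketal bond (benzylic C7–O), and chemoselectivity against 1,2-hydride shift and against silane hydrogenolysis of the benzylic ethers, for which the capture is intramolecular and the silane is added only after the expansion, at −78 °C, where only the ketal should ionise.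

**Compound list**
1 | (+)-ferruginol (abieta-8,11,13-trien-12-ol, 5S,10S) | Oc1cc2c(cc1C(C)C)CC[C@H]1C(C)(C)CCC[C@]21C | starting material
2 | ferruginol methyl ether (12-methoxyabieta-8,11,13-triene) | COc1cc2c(cc1C(C)C)CC[C@H]1C(C)(C)CCC[C@]21C | intermediate
3 | 12-methoxyabieta-6,8,11,13-tetraene | COc1cc2c(cc1C(C)C)C=C[C@H]1C(C)(C)CCC[C@]21C | intermediate
4 | 12-methoxyabieta-8,11,13-triene-6α,7α-diol | COc1cc2c(cc1C(C)C)[C@H](O)[C@H](O)[C@H]1C(C)(C)CCC[C@]21C | intermediate
5 | 6α,7α-bis(trimethylsilyloxy)-12-methoxyabieta-8,11,13-triene | COc1cc2c(cc1C(C)C)[C@H](O[Si](C)(C)C)[C@H](O[Si](C)(C)C)[C@H]1C(C)(C)CCC[C@]21C | intermediate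
6 | 12-methoxyabieta-8,11,13-trien-7-one (sugiol methyl ether) | COc1cc2c(cc1C(C)C)C(=O)C[C@H]1C(C)(C)CCC[C@]21C | intermediate
7 | 12-methoxy-7-(triethylsilyloxy)abieta-6,8,11,13-tetraene | COc1cc2c(cc1C(C)C)C(O[Si](CC)(CC)CC)=C[C@H]1C(C)(C)CCC[C@]21C | intermediate
8 | 6α,7α-epoxy-12-methoxy-7β-(triethylsilyloxy)abieta-8,11,13-triene (forms in the flask in step 7) | COc1cc2c(cc1C(C)C)[C@]3(O[Si](CC)(CC)CC)O[C@@H]3[C@H]1C(C)(C)CCC[C@]21C | intermediate
9 | 12-methoxy-6α-(triethylsilyloxy)abieta-8,11,13-trien-7-one | COc1cc2c(cc1C(C)C)C(=O)[C@H](O[Si](CC)(CC)CC)[C@H]1C(C)(C)CCC[C@]21C | intermediate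
10 | spiro-1,3-dioxolane: ketal of C7' of 9 with the 6α- and 7α-oxygens of the diol half, 6'α-OSiEt3 retained; configuration at the spiro carbon C7' not controlled, both epimers converge (forms in the flask in step 8) | COc1cc2c(cc1C(C)C)[C@@H]3OC4(O[C@@H]3[C@H]5C(C)(C)CCC[C@]25C)c6cc(C(C)C)c(OC)cc6[C@@]7(C)CCCC(C)(C)[C@@H]7[C@H]4O[Si](CC)(CC)CC | intermediate
11 | ring-expanded 1,4-dioxane (C7β–O–C6'α and C6α–O–C7') carrying OSiEt3 on the ketal carbon C7'; configuration at C7' not defined (forms in the flask in step 8) | COc1cc2c(cc1C(C)C)[C@H]1O[C@H]3C(O[Si](CC)(CC)CC)(O[C@@H]1[C@H]1C(C)(C)CCC[C@]21C)c1cc(C(C)C)c(OC)cc1[C@@]1(C)CCCC(C)(C)[C@H]31 | intermediate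
12 | CNP0327150.1, head-to-tail bis-ether dimer (6α-O–7'β and 7β-O–6'α, trans-fused 1,4-dioxane) | COc1cc2c(cc1C(C)C)[C@H]1O[C@H]3[C@H](O[C@@H]1[C@H]1C(C)(C)CCC[C@]21C)c1cc(C(C)C)c(OC)cc1[C@@]1(C)CCCC(C)(C)[C@H]31 | target

**Totals**
Total step count: 8. Longest linear sequence: 5 steps (1 → 2 → 3 → 4 → 8, or 1 → 5 → 6 → 7 → 8).

**Steps most likely to fail**

1. Step 8 (Proposed new method). Three processes are at risk. Ketalisation of the hindered aryl ketone may stay incomplete. The benzylic cation may collapse by 1,2-hydride shift from C6 (semipinacol-type) faster than it is captured by O6'. The silane may hydrogenolyse benzylic C–O bonds. Fallback with known chemistry: setting out from alkene 3, epoxidation with dimethyldioxirane (acetone, 0 °C) from the α face should give the 6α,7α-epoxide F1. BF3·OEt2 (catalytic, CH2Cl2, −78 °C) should then bring about the known Lewis-acid head-to-tail dimerisation of aryl epoxides to 2,5-diaryl-1,4-dioxanes: each epoxide oxygen stays on C6 and attacks the benzylic C7 of the partner with inversion. This comes back to the route at target 12.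

2. Step 2. The dehydrogenation may lose site selectivity (hydride abstraction at the isopropyl methine) or run on to over-oxidised products. Fallback: setting out from ketone 6, NaBH4 (MeOH, 0 °C) should give 12-methoxyabieta-8,11,13-trien-7β-ol F2 by α-face hydride delivery. Acid-catalysed dehydration (TsOH, toluene, 80 °C) then comes back to the route at alkene 3.

3. Step 7. The peracid may insert into the aryl ketone (Baeyer–Villiger), or the silyl group may be lost before the 1,4-shift. Fallback: setting out from diol 4, chemoselective oxidation of the p-methoxybenzylic hydroxyl with DDQ (CH2Cl2, rt) should give 6α-hydroxy-12-methoxyabieta-8,11,13-trien-7-one F3. Silylation with TESOTf and 2,6-lutidine (CH2Cl2, −78 °C) then comes back to the route at ketone 9.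

**Further compounds**
F1 | step 8 | 6α,7α-epoxy-12-methoxyabieta-8,11,13-triene | COc1cc2c(cc1C(C)C)[C@@H]3O[C@@H]3[C@H]1C(C)(C)CCC[C@]21C
F2 | step 2 | 12-methoxyabieta-8,11,13-trien-7β-ol | COc1cc2c(cc1C(C)C)[C@@H](O)C[C@H]1C(C)(C)CCC[C@]21C
F3 | step 7 | 6α-hydroxy-12-methoxyabieta-8,11,13-trien-7-one | COc1cc2c(cc1C(C)C)C(=O)[C@H](O)[C@H]1C(C)(C)CCC[C@]21C
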